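The earlier runs and the new flask are calculated from invented constants; the scatter is artificial.

I will forecast one number from these runs and leave the rest of the flask unforecast.

| flask | Z | X | remark | time |
|---|---|---|---|---|
| Monday's | 1.5 M | 0.23 M | run made earlier |  |
| Sunday's | 1.5 M | 0.33 M | run made earlier |  |
| south-west | 1.5 M | 0.500 M |  | 8.0 d |
| north | 1.5 M | 0.300 M |  | 4.0 d |

- Monday's (time / h: D / %, L / %): 4.00: 8.9, 3.2; 8.00: 8.9, 6.0; 15.0: 8.1, 7.7; 25.0: 9.4, 8.8; 50.0: 9.1, 9.3
- Sunday's (time / h: D / %, L / %): 4.00: 8.2, 3.4; 12.0: 8.8, 6.8; 20.0: 7.8, 7.6; 30.0: 8.6, 8.1; 50.0: 7.9, 7.2

(standard deviation of a reading: 0.5 percentage points)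

- which of the two ends with the higher share of D in all that became D or L ("neither" if they lie within 2 percentage points) (south-west / north / neither)
- share of D in all that became D or L, south-west
- share of D in all that became D or L, north



*Which number?* 0.0203, the late log ratio: the common logarithm of cD/cL, pooled over the last two readings of both runs. Zero means equal shares, and the share of D follows directly, here 51.2%.

*Why only late readings?* L is still climbing early, from 3.2% at 4.00 h in Monday's run, and the ratio has not yet levelled off there.

*Does X move it?* Look at the two runs apart. Monday's gives 0.00949 and Sunday's 0.0328. Yet D and L together end lower on Sunday, 15.1% against 18.4%. So X changes how much, and I see no sign that it changes the split. The gap of 0.0233 is within what a scatter of 0.5 percentage points per reading allows.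

*And the weak spot?* South-west's 0.500 M of X lies beyond both runs, and no run tests it. I assume the ratio holds there, as thermodynamic control of the split between D and L would have it. Both flasks also run past the last reading. My answer: neither, both near 51.2%.

The forecast says south-west, with 60% there and 52% in north, on the ground that L “levels off lower when more X is present”.

The flasks give 47.6% in south-west and 47.6% in north, so the answer is neither; the two are equal, and 3.6 points below my share.

    L ⇌ Z (k = 0.00980 h⁻¹)
    D ⇌ L (K = 1.10, k = 0.120 h⁻¹)
    Z + X → J (k = 2.50 M⁻¹ h⁻¹)
    Z ⇌ D (K = 0.130, k = 0.140 h⁻¹)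

Take the north flask with 0.75 M of X in place of 0.300 M. Holding the late log ratio at 0.0203, I again expect the share to stay where north's does. This neighbour ends at 5.11% of D and 5.62% of L, less than north's 8.17% and 8.99%, with 50.0% as J and 0% of its X left. Its logarithm of cD/cL is −0.0413, which is 0.0616 below my number, and its share of D is 47.6%.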